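**Plan**
- Retrosynthesis, in order: the C9–H/Δ7 unit is traced to a Δ8-7-ketone (tosylhydrazone reduction with hydrogen shift); the O–C11 and C9–C11 bonds to isofraxidin and a C9 spiro-epoxide; then the C3–C4 bond of ring A is cut; last the C10–C1 and C10–CH3 bonds, which leaves (R)-carvone.
- Enabling feature: C4 is quaternary, carries two methyl groups, hangs on C5 of ring B and is flanked by the oxygenated C3. A C5 isopropenyl group is therefore a latent tertiary C4 radical (H• adds to its CH2, which becomes the second methyl), and C3 is an aldehyde on a C10–C1–C2 tether.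
- Forward: ring B is carvone; two enolate alkylations build quaternary C10; ring A is closed by radical addition to the aldehyde; C11 and the coumarin are attached at C9; the enone is transposed and reduced.
- Stereochemistry: C5 from (R)-carvone; C10 by alkylation anti to the isopropenyl group; C3 in the ring closure (equatorial alkoxyl); C9 last, by suprafacial hydrogen delivery from a 7β-diazene.

Key step: step 4

Remark: the target is read as the 3β-acetoxy-5α-H-9β-H-10β-methyl drim-7-ene (3S,5R,9R,10S), so C11 is trans to the C10 methyl group. Drimane numbers are used throughout (ring A = C1–C5, C10; ring B = C5–C10; C11 = OCH2 on C9); β is the face of the C10 methyl group.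

**Step 1**
Reactants: 1 (R)-(−)-carvone
Product: 3 (5R,6S)-2,6-dimethyl-5-(prop-1-en-2-yl)cyclohex-2-en-1-one (trans-6-methylcarvone; major epimer), via lithium dienolate 2 (not isolated)
Conditions: LiN(iPr)2 (LDA), THF, −78 °C; MeI, −78 → 0 °C
Reagents that add atoms: methyl iodide, CI
Why: Kinetic α′-deprotonation of the enone and C-methylation of the cross-conjugated dienolate (enolate alkylation) is the standard first alkylation of carvone; the new centre forms mainly trans to the isopropenyl group but is enolized again in step 2, so both epimers are carried on, and C5 is untouched.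

**Step 2**
Reactants: 3 trans-6-methylcarvone (with its C6 epimer)
Product: 5 (5S,6S)-2,6-dimethyl-5-(prop-1-en-2-yl)-6-(prop-2-yn-1-yl)cyclohex-2-en-1-one, via lithium enolate 4 (not isolated)
Conditions: LiN(iPr)2 (LDA), THF, −78 → −20 °C; propargyl bromide, DMPU, −78 °C → rt
Reagents that add atoms: propargyl bromide (3-bromoprop-1-yne), BrCC#C
Why: Substrate-controlled alkylation of the tetrasubstituted enolate by the activated propargylic bromide should occur on the face anti to the neighbouring C5 isopropenyl group, so the three-carbon chain ends trans and the methyl cis to isopropenyl, which is the C10 configuration of the target.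

**Step 3**
Reactants: 5 propargyl ketone
Product: 6 3-[(1S,6S)-1,3-dimethyl-2-oxo-6-(prop-1-en-2-yl)cyclohex-3-en-1-yl]propanal
Conditions: CpRu(MeCN)3PF6 (5 mol %), 5,5′-bis(trifluoromethyl)-2,2′-bipyridine (5 mol %), NMP–H2O 4:1, 25 °C
Reagents that add atoms: water, O
Why: Ruthenium-catalysed anti-Markovnikov hydration of the terminal alkyne should give the aldehyde directly under neutral conditions, leaving the enone, the isopropenyl group and both stereocentres untouched; no stereocentre is formed.

**Step 4**
Reactants: 6 enone aldehyde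
Product: 9 (4aS,6S,8aS)-6-hydroxy-2,5,5,8a-tetramethyl-4a,5,6,7,8,8a-hexahydronaphthalen-1(4H)-one (3β-hydroxy-11-nordrim-7-en-9-one), via tertiary C4 radical 7 (not isolated), via C3 alkoxyl radical 8 (not isolated)
Conditions: Fe(acac)3 (30 mol %), PhSiH3 (2.5 equiv), EtOH, 60 °C, 0.02 M
Reagents that add atoms: none
Why: Trivalent iron and PhSiH3 in ethanol form an iron hydride that transfers a hydrogen atom to the CH2 terminus of the 1,1-disubstituted C5 isopropenyl group, so C4 becomes tertiary radical 7 already bearing both methyl groups; 7 adds to the aldehyde carbon C3 to give alkoxyl radical 8, which is reduced and protonated (divalent iron, ethanol) to the alcohol while trivalent iron is returned. The closest known reaction type is the iron-hydride hydrogen-atom-transfer reductive cyclization of alkene-tethered ketones, together with intermolecular additions of such radicals to aldehydes. Ring A closes in the 6-exo-trig mode onto the C=O bond (ring atoms C4, C5, C10, C1, C2, C3), and because the isopropenyl group and the propanal chain are trans and both equatorial on ring B, the new ring can only be trans-fused. C3 is the one new stereocentre: in the chair-like transition state the carbonyl oxygen should lie pseudo-equatorial, away from the axial hydrogens on C1 and C5, and since the addition is reversible the more stable equatorial (3β) alkoxyl radical should be the one trapped; C4 is not stereogenic. The step needs hydrogen-atom transfer to the electron-rich isopropenyl alkene in preference to the electron-poor trisubstituted enone alkene and to silane reduction of the aldehyde, and it needs the radical to choose the aldehyde; geometry secures the latter, because the enone carbons could only close a four-membered or bridged ring.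

**Step 5**
Reactants: 9 hydroxy enone
Product: 11 9β,11-epoxydrim-7-en-3β-ol (spiro-oxirane on C9), via sulfonium betaine 10 (not isolated)
Conditions: Me3SI (3 equiv), n-BuLi (2.8 equiv), THF, −10 °C; then 9, −10 °C → rt
Reagents that add atoms: trimethylsulfonium iodide, C[S+](C)C.[I-]
Why: Corey–Chaykovsky epoxidation, in which dimethylsulfonium methylide adds 1,2 to the enone carbonyl, should occur from the α face anti to the axial C10 methyl group before the betaine closes with loss of dimethyl sulfide; the C9 configuration (oxygen β) is of no consequence because C9 becomes trigonal in step 8, and the C3 hydroxyl only consumes one equivalent of ylide.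

**Step 6**
Reactants: 11 vinyl spiro-epoxide; 12 isofraxidin (7-hydroxy-6,8-dimethoxy-2H-chromen-2-one)
Product: 13 7-[(3β,9β-dihydroxydrim-7-en-11-yl)oxy]-6,8-dimethoxy-2H-chromen-2-one
Conditions: 12 (1.5 equiv), Cs2CO3 (0.3 equiv), DMF, 90 °C
Reagents that add atoms: none
Why: Base-catalysed SN2 opening of the epoxide by deprotonated isofraxidin should occur at the primary carbon C11, the only accessible terminus of the 2,2-disubstituted oxirane, and the tertiary alkoxide formed deprotonates the next phenol, so catalytic base suffices; no stereocentre is changed.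

**Step 7**
Reactants: 13 diol
Product: 14 7-[(3β-acetoxy-9β-hydroxydrim-7-en-11-yl)oxy]-6,8-dimethoxy-2H-chromen-2-one
Conditions: Ac2O (1.5 equiv), pyridine, DMAP (cat.), CH2Cl2, 0 °C → rt
Reagents that add atoms: acetic anhydride, CC(=O)OC(C)=O
Why: Acylation distinguishes the secondary equatorial C3 hydroxyl from the tertiary allylic C9 hydroxyl next to quaternary C10, which stays free for step 8; C3 keeps its configuration because its C–O bond is not broken.

**Step 8**
Reactants: 14 tertiary allylic alcohol
Product: 17 7-[(3β-acetoxy-7-oxodrim-8-en-11-yl)oxy]-6,8-dimethoxy-2H-chromen-2-one, via tertiary chlorochromate ester 15 (not isolated), via C7 chlorochromate ester 16 (not isolated)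
Conditions: (C5H5NH)[CrO3Cl] (pyridinium chlorochromate, 3 equiv), NaOAc, 4 Å MS, CH2Cl2, rt
Reagents that add atoms: pyridinium chlorochromate, [O-][Cr](=O)(=O)Cl.c1cc[nH+]cc1
Why: Babler–Dauben oxidative transposition, in which the tertiary allylic chromate ester undergoes a [3,3] shift to C7 and is oxidised there, moves the oxygen function from C9 to C7 and the alkene to C8=C9, so C9 now carries C11 on a tetrasubstituted double bond; acetate, aryl ether and coumarin are inert to the reagent.

**Step 9**
Reactants: 17 enone
Product: 18 (E)-tosylhydrazone of 17 at C7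
Conditions: TsNHNH2 (1.5 equiv), PPTS (cat.), EtOH, 60 °C
Reagents that add atoms: 4-methylbenzenesulfonohydrazide, Cc1ccc(cc1)S(=O)(=O)NN
Why: Hydrazone formation at the unhindered conjugated C7 ketone under mild acid catalysis should be clean because the β-carbon C9 is fully substituted and cannot take up the hydrazide by conjugate addition; no stereocentre is formed.

**Step 10**
Reactants: 18 tosylhydrazone
Product: 21 7-{[(1R,4aR,6S,8aS)-6-acetoxy-2,5,5,8a-tetramethyl-1,4,4a,5,6,7,8,8a-octahydronaphthalen-1-yl]methoxy}-6,8-dimethoxy-2H-chromen-2-one (target), via N-boryl tosylhydrazine 19 (not isolated), via 7β-diazene 20 (not isolated)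
Conditions: catecholborane (3 equiv), CHCl3, 0 °C; then NaOAc·3H2O, 60 °C
Reagents that add atoms: none
Why: In this alkene-transposing reduction of an α,β-unsaturated tosylhydrazone, catecholborane should deliver hydride to C7 axially from the α face (as in angularly methylated octalone tosylhydrazones, which give the cis product), acetate then releases sulfinate to give the 7β-diazene, and its retro-ene loss of N2 transfers hydrogen suprafacially to the β face of C9 while the alkene returns to C7=C8, setting the last stereocentre (9β-H, C11 α); ester, lactone and aryl ether should not react with catecholborane at 0 °C.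

**Compound list**
1 | (R)-(−)-carvone | O=C1C(C)=CC[C@@H](C(C)=C)C1 | starting material
2 | cross-conjugated lithium dienolate of 1 | [Li+].[O-]C1=C[C@H](C(C)=C)CC=C1C | intermediate (not isolated)
3 | (5R,6S)-2,6-dimethyl-5-(prop-1-en-2-yl)cyclohex-2-en-1-one (major epimer; the 6R epimer is carried along) | O=C1C(C)=CC[C@@H](C(C)=C)[C@@H]1C | intermediate
4 | tetrasubstituted lithium enolate of 3 | [Li+].[O-]C1=C(C)[C@H](C(C)=C)CC=C1C | intermediate (not isolated)
5 | (5S,6S)-2,6-dimethyl-5-(prop-1-en-2-yl)-6-(prop-2-yn-1-yl)cyclohex-2-en-1-one | O=C1C(C)=CC[C@@H](C(C)=C)[C@]1(C)CC#C | intermediate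
6 | 3-[(1S,6S)-1,3-dimethyl-2-oxo-6-(prop-1-en-2-yl)cyclohex-3-en-1-yl]propanal | O=C1C(C)=CC[C@@H](C(C)=C)[C@]1(C)CCC=O | intermediate
7 | tertiary C4 radical from 6 | O=C1C(C)=CC[C@@H]([C](C)C)[C@]1(C)CCC=O | intermediate (not isolated)
8 | C3 alkoxyl radical (3β-O) | O=C1C(C)=CC[C@H]2C(C)(C)[C@@H]([O])CC[C@]12C | intermediate (not isolated)
9 | 3β-hydroxy-11-nordrim-7-en-9-one | O=C1C(C)=CC[C@H]2C(C)(C)[C@@H](O)CC[C@]12C | intermediate
10 | sulfonium betaine (C9 alkoxide, C3 lithium alkoxide) | C[S+](C)C[C@]1([O-])C(C)=CC[C@H]2C(C)(C)[C@@H]([O-])CC[C@]12C.[Li+] | intermediate (not isolated)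
11 | 9β,11-epoxydrim-7-en-3β-ol | C1O[C@]12C(C)=CC[C@H]3C(C)(C)[C@@H](O)CC[C@]23C | intermediate
12 | isofraxidin | COc1cc2ccc(=O)oc2c(OC)c1O | starting material
13 | 7-[(3β,9β-dihydroxydrim-7-en-11-yl)oxy]-6,8-dimethoxy-2H-chromen-2-one | COc1cc2ccc(=O)oc2c(OC)c1OC[C@]1(O)C(C)=CC[C@H]2C(C)(C)[C@@H](O)CC[C@]12C | intermediate
14 | 7-[(3β-acetoxy-9β-hydroxydrim-7-en-11-yl)oxy]-6,8-dimethoxy-2H-chromen-2-one | COc1cc2ccc(=O)oc2c(OC)c1OC[C@]1(O)C(C)=CC[C@H]2C(C)(C)[C@@H](OC(C)=O)CC[C@]12C | intermediate
15 | C9 chlorochromate ester of 14 | COc1cc2ccc(=O)oc2c(OC)c1OC[C@]1(O[Cr](=O)(=O)Cl)C(C)=CC[C@H]2C(C)(C)[C@@H](OC(C)=O)CC[C@]12C | intermediate (not isolated)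
16 | transposed C7β chlorochromate ester (Δ8) | COc1cc2ccc(=O)oc2c(OC)c1OCC1=C(C)[C@@H](O[Cr](=O)(=O)Cl)C[C@H]2C(C)(C)[C@@H](OC(C)=O)CC[C@]12C | intermediate (not isolated)
17 | 7-[(3β-acetoxy-7-oxodrim-8-en-11-yl)oxy]-6,8-dimethoxy-2H-chromen-2-one | COc1cc2ccc(=O)oc2c(OC)c1OCC1=C(C)C(=O)C[C@H]2C(C)(C)[C@@H](OC(C)=O)CC[C@]12C | intermediate
18 | (E)-C7 tosylhydrazone of 17 | COc1cc2ccc(=O)oc2c(OC)c1OCC1=C(C)/C(=N/NS(=O)(=O)c3ccc(C)cc3)C[C@H]2C(C)(C)[C@@H](OC(C)=O)CC[C@]12C | intermediate
19 | 7β-[N-(1,3,2-benzodioxaborol-2-yl)-N′-tosylhydrazinyl]drim-8-ene derivative | COc1cc2ccc(=O)oc2c(OC)c1OCC1=C(C)[C@@H](N(B3Oc4ccccc4O3)NS(=O)(=O)c3ccc(C)cc3)C[C@H]2C(C)(C)[C@@H](OC(C)=O)CC[C@]12C | intermediate (not isolated)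
20 | 7β-diazenyldrim-8-ene derivative (allylic diazene) | COc1cc2ccc(=O)oc2c(OC)c1OCC1=C(C)[C@@H](N=N)C[C@H]2C(C)(C)[C@@H](OC(C)=O)CC[C@]12C | intermediate (not isolated)
21 | 7-{[(3S,5R,9R,10S)-3-acetoxydrim-7-en-11-yl]oxy}-6,8-dimethoxy-2H-chromen-2-one | COc1cc2ccc(=O)oc2c(OC)c1OC[C@@H]1C(C)=CC[C@H]2C(C)(C)[C@@H](OC(C)=O)CC[C@]12C | target

**Totals**
Total steps: 10. Longest linear sequence: 10 steps (from 1; isofraxidin 12 enters at step 6).

**Steps most likely to fail**

1. Step 4. The silane and iron hydride may reduce the aldehyde before hydrogen-atom transfer to the alkene, or the alkoxyl radical may reopen faster than it is trapped, so that uncyclized reduced material accumulates; face selectivity at C3 may also be modest. The fallback sets out from 6 and comes back at 9. Markovnikov addition of HBr (HBr in AcOH, 0 °C) to the isopropenyl group gives the tertiary bromide 3-[6-(2-bromopropan-2-yl)-1,3-dimethyl-2-oxocyclohex-3-en-1-yl]propanal F1. A tin-hydride chain cyclization (Bu3SnH, AIBN, benzene, 80 °C, slow addition) then generates the same C4 radical without any hydride reagent and traps the alkoxyl radical by fast hydrogen transfer from tin, giving 9. If the C3 epimers form as a mixture, they are converged by oxidation (Dess–Martin periodinane, CH2Cl2) to 11-nordrim-7-ene-3,9-dione F2 and reduction of the saturated C3 ketone from the axial direction (NaBH4, MeOH–CH2Cl2, −78 °C), which returns 9.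

2. Step 6. SN2 attack of the doubly ortho-substituted, weakly nucleophilic phenoxide at the neopentyl-like C11 may be too slow, with thermal decomposition of the vinyl epoxide instead. The fallback sets out from 9 and comes back at 17; it brings in C11 with its oxygen protected and makes the aryl ether later at an allylic carbon. Addition of [(4-methoxybenzyloxy)methyl]lithium (from tributyl[(4-methoxybenzyloxy)methyl]stannane, itself made from 4-methoxybenzyl alcohol and tributyl(iodomethyl)stannane, and n-BuLi, THF, −78 °C) to the C9 ketone gives 11-O-(4-methoxybenzyl)drim-7-ene-3β,9β,11-triol F3. Selective acetylation (Ac2O, pyridine, DMAP) gives its 3-acetate F4. Oxidative transposition with (C5H5NH)[CrO3Cl] gives 3β-acetoxy-11-(4-methoxybenzyloxy)drim-8-en-7-one F5. DDQ (CH2Cl2–H2O) liberates 3β-acetoxy-11-hydroxydrim-8-en-7-one F6, whose primary allylic hydroxyl is coupled with 12 under Mitsunobu conditions (PPh3, DIAD, THF) to give 17.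

3. Step 10. Hydride delivery to C7 of the hydrazone may occur with poor or opposite facial selectivity, which would place the diazene on the α face and deliver hydrogen to the α face of C9. The fallback sets out from 17 and comes back at 21; it sets C7 on an isolable alcohol and introduces nitrogen with inversion. Luche reduction (NaBH4, CeCl3·7H2O, MeOH, −40 °C) gives the allylic alcohols. The 7α-alcohol 7-[(3β-acetoxy-7α-hydroxydrim-8-en-11-yl)oxy]-6,8-dimethoxy-2H-chromen-2-one F7, which is the epimer expected from the same β-face attack, is separated; any 7β-alcohol is returned to 17 with MnO2. Mitsunobu displacement of F7 with 2-nitrobenzenesulfonylhydrazide (PPh3, DEAD, N-methylmorpholine, −30 °C → rt) inverts C7 to the 7β-[1-(2-nitrobenzenesulfonyl)hydrazinyl] compound F8, which loses the sulfinic acid on warming to give diazene 20 and hence 21.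

**Further compounds**
F1 | step 4 | 3-[6-(2-bromopropan-2-yl)-1,3-dimethyl-2-oxocyclohex-3-en-1-yl]propanal (HBr adduct of 6) | O=C1C(C)=CC[C@@H](C(C)(C)Br)[C@]1(C)CCC=O
F2 | step 4 | 11-nordrim-7-ene-3,9-dione | O=C1C(C)=CC[C@H]2C(C)(C)C(=O)CC[C@]12C
F3 | step 6 | 11-O-(4-methoxybenzyl)drim-7-ene-3β,9β,11-triol | COc1ccc(COC[C@]2(O)C(C)=CC[C@H]3C(C)(C)[C@@H](O)CC[C@]23C)cc1
F4 | step 6 | 3-acetate of F3 | COc1ccc(COC[C@]2(O)C(C)=CC[C@H]3C(C)(C)[C@@H](OC(C)=O)CC[C@]23C)cc1
F5 | step 6 | 3β-acetoxy-11-(4-methoxybenzyloxy)drim-8-en-7-one | COc1ccc(COCC2=C(C)C(=O)C[C@H]3C(C)(C)[C@@H](OC(C)=O)CC[C@]23C)cc1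
F6 | step 6 | 3β-acetoxy-11-hydroxydrim-8-en-7-one | OCC1=C(C)C(=O)C[C@H]2C(C)(C)[C@@H](OC(C)=O)CC[C@]12C
F7 | step 10 | 7-[(3β-acetoxy-7α-hydroxydrim-8-en-11-yl)oxy]-6,8-dimethoxy-2H-chromen-2-one | COc1cc2ccc(=O)oc2c(OC)c1OCC1=C(C)[C@H](O)C[C@H]2C(C)(C)[C@@H](OC(C)=O)CC[C@]12C
F8 | step 10 | 7β-[1-(2-nitrobenzenesulfonyl)hydrazinyl] analogue of F7 | COc1cc2ccc(=O)oc2c(OC)c1OCC1=C(C)[C@@H](N(N)S(=O)(=O)c3ccccc3[N+](=O)[O-])C[C@H]2C(C)(C)[C@@H](OC(C)=O)CC[C@]12C
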